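The indole is cut at the C7–C7a bond of its benzo ring, which leads back to a 3,4-disubstituted N-methylpyrrole carrying an ester and an (E)-2-bromo-1-en-3-ynyl chain that ends in a bromoalkyne. A carbophilic catalyst turns that bromoalkyne into a bromovinylidene: the terminal bromine slides one carbon inward and the free pyrrole α-carbon closes onto the carbene carbon. One operation therefore builds the benzo ring and sets the vicinal C5–Br/C6–Br pair beside C7–H, with no electrophilic bromination of the carbocycle. The C3 ester blocks the second ring neighbour of the chain and later directs bromination at C2 before it is adjusted to the aldehyde.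

Key step: step 10

Remark on the chemistry: the target has no stereocentre. The only stereochemical element of the route is the bromoalkene geometry, which must be E (pyrrole and the future alkyne carbon on the same side, bromine opposite the pyrrole, since Br outranks C). The olefination reagent 8 is assumed not to be purchasable and is made in two steps from the commercial trifluoroethyl phosphonoacetate 6.

Step 1
Reactants: 1 p-toluenesulfonylmethyl isocyanide (TosMIC); 2 methyl (E)-4,4-dimethoxybut-2-enoate
Product: 3 methyl 4-(dimethoxymethyl)-1H-pyrrole-3-carboxylate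
Conditions: NaH, Et2O–DMSO, 0 °C to rt
Reagents that add atoms: none
Why: Van Leusen pyrrole synthesis, in which the TosMIC anion adds to the β-carbon of the enoate, the enolate closes onto the isocyanide carbon and loss of p-toluenesulfinate with tautomerization gives the 3,4-disubstituted pyrrole, the acetal being inert to base.

Step 2
Reactants: 3 methyl 4-(dimethoxymethyl)-1H-pyrrole-3-carboxylate
Product: 5 methyl 4-formyl-1-methylpyrrole-3-carboxylate, via N-methyl acetal 4 (not isolated)
Conditions: NaH, MeI, DMF, 0 °C to rt; then 1 M aq HCl, THF, rt
Reagents that add atoms: iodomethane, CI; water, O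
Why: N-alkylation of the pyrrolide anion followed by acid-catalysed acetal hydrolysis in the work-up, which the ring ester (a vinylogous carbamate) should survive at room temperature.

Step 3
Reactants: 6 methyl 2-[bis(2,2,2-trifluoroethoxy)phosphoryl]acetate
Product: 7 methyl 2,2-dibromo-2-[bis(2,2,2-trifluoroethoxy)phosphoryl]acetate
Conditions: Br2, aq NaOH, 0 °C
Reagents that add atoms: bromine, BrBr
Why: Exhaustive electrophilic α-bromination of the active-methylene phosphonoacetate by hypobromite (haloform-type halogenation of a stabilized carbanion), chosen because full dibromination avoids mixtures of mono- and dibromide.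

Step 4
Reactants: 7 methyl 2,2-dibromo-2-[bis(2,2,2-trifluoroethoxy)phosphoryl]acetate
Product: 8 methyl 2-bromo-2-[bis(2,2,2-trifluoroethoxy)phosphoryl]acetate (racemic)
Conditions: SnCl2·2H2O, EtOH–H2O, 0 °C
Reagents that add atoms: none
Why: Reductive mono-debromination of an activated gem-dibromide by SnCl2 (two-electron abstraction of positive bromine, then protonation), which should stop at the monobromide because the remaining C–Br bond is much less activated.

Step 5
Reactants: 5 methyl 4-formyl-1-methylpyrrole-3-carboxylate; 8 methyl 2-bromo-2-[bis(2,2,2-trifluoroethoxy)phosphoryl]acetate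
Product: 9 methyl 4-[(E)-2-bromo-3-methoxy-3-oxoprop-1-en-1-yl]-1-methylpyrrole-3-carboxylate
Conditions: KOt-Bu, 18-crown-6, THF, −78 °C
Reagents that add atoms: none
Why: Horner–Wadsworth–Emmons olefination with a Still–Gennari-type bis(trifluoroethyl) bromophosphonate under dissociating conditions, where fast irreversible elimination from the kinetic adduct should place the pyrrole cis to the ester, i.e. give the (E)-α-bromoacrylate.

Step 6
Reactants: 9 methyl 4-[(E)-2-bromo-3-methoxy-3-oxoprop-1-en-1-yl]-1-methylpyrrole-3-carboxylate
Product: 10 methyl 4-[(E)-2-bromo-3-hydroxyprop-1-en-1-yl]-1-methylpyrrole-3-carboxylate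
Conditions: i-Bu2AlH (2.2 equiv), CH2Cl2, −78 °C; aq potassium sodium tartrate work-up
Reagents that add atoms: none
Why: 1,2-Selective aluminium hydride reduction of an ester to the allylic alcohol, expected to take the α-bromoacrylate (inductively activated and twisted out of conjugation) in preference to the ring ester, which is a deactivated vinylogous carbamate.

Step 7
Reactants: 10 methyl 4-[(E)-2-bromo-3-hydroxyprop-1-en-1-yl]-1-methylpyrrole-3-carboxylate
Product: 11 methyl 4-[(E)-2-bromo-3-oxoprop-1-en-1-yl]-1-methylpyrrole-3-carboxylate
Conditions: MnO2, CH2Cl2, rt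
Reagents that add atoms: none
Why: MnO2 oxidation of an allylic alcohol under neutral conditions, which should leave the alkene geometry, the vinylic bromide and the ester untouched.

Step 8
Reactants: 11 methyl 4-[(E)-2-bromo-3-oxoprop-1-en-1-yl]-1-methylpyrrole-3-carboxylate; 12 carbon tetrabromide
Product: 13 methyl 1-methyl-4-[(1E)-2,4,4-tribromobuta-1,3-dien-1-yl]pyrrole-3-carboxylate
Conditions: PPh3 (4 equiv), CH2Cl2, 0 °C
Reagents that add atoms: none
Why: Ramirez dibromo-olefination (first half of the Corey–Fuchs sequence), a Wittig reaction of the ylide Ph3P=CBr2 with the aldehyde that does not involve the ester or the trisubstituted alkene.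

Step 9
Reactants: 13 methyl 1-methyl-4-[(1E)-2,4,4-tribromobuta-1,3-dien-1-yl]pyrrole-3-carboxylate
Product: 14 methyl 4-[(E)-2,4-dibromobut-1-en-3-yn-1-yl]-1-methylpyrrole-3-carboxylate
Conditions: DBU, DMSO, rt
Reagents that add atoms: none
Why: Base-induced anti-dehydrobromination (E2) of a 1,1-dibromoalkene to the 1-bromoalkyne, with the inner vinylic bromide spared because the hydrogen on chain C1 is syn to it in the (E)-alkene.

Step 10
Reactants: 14 methyl 4-[(E)-2,4-dibromobut-1-en-3-yn-1-yl]-1-methylpyrrole-3-carboxylate
Product: 15 methyl 5,6-dibromo-1-methylindole-3-carboxylate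
Conditions: AuCl (10 mol %), toluene, 80 °C
Reagents that add atoms: none
Why: Proposed new method: AuCl binds the bromoalkyne and triggers a 1,2-bromine shift to a gold bromovinylidene in which the migrated bromine sits on the future C6 and the carbene carbon is the future C7; this carbon, the bromoalkene and the pyrrole C4=C5 bond form a hexatriene that closes by a six-electron electrocyclization (equivalently, attack of the pyrrole α-carbon on the carbene), and proton loss from the former pyrrole C5 with protodeauration at C7 gives the aromatic ring. The closest known reaction type is the AuCl- or W(CO)5(THF)-catalysed cycloisomerization of 1-haloalkynes attached to biaryls or styrenes, which gives halophenanthrenes and halonaphthalenes with 1,2-halogen migration; closure onto a pyrrole from an enyne that already carries a vinylic bromine has not been shown. The single new ring, the benzo ring, closes in a 6-endo sense at the former alkyne terminus and forms only the C7–C7a bond. No stereocentre is created. The step needs the shift pathway to outrun direct 6-endo attack of the pyrrole on the unshifted alkyne, which would give the 5,7-dibromo isomer; the halide-bound, carbophilic monovalent gold catalyst in a non-coordinating solvent favours vinylidene formation and the C3 ester tempers the nucleophilicity of the pyrrole. Site selectivity rests on the (E)-alkene, which holds the alkyne beside the free α-carbon, and on the ester, which occupies the only other ring neighbour of the chain.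

Step 11
Reactants: 15 methyl 5,6-dibromo-1-methylindole-3-carboxylate
Product: 17 methyl 2,5,6-tribromo-1-methylindole-3-carboxylate, via C2-lithioindole ester 16 (not isolated)
Conditions: LiN(i-Pr)2, THF, −78 °C; then BrCCl2CCl2Br, −78 °C to rt
Reagents that add atoms: 1,2-dibromo-1,1,2,2-tetrachloroethane, BrC(Cl)(Cl)C(Cl)(Cl)Br
Why: Directed metalation, in which the C3 ester and the ring nitrogen make C2–H the most acidic site so that the lithium amide should remove it at −78 °C faster than it disturbs the aryl bromides, followed by positive-bromine transfer to the aryllithium.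

Step 12
Reactants: 17 methyl 2,5,6-tribromo-1-methylindole-3-carboxylate
Product: 18 (2,5,6-tribromo-1-methylindol-3-yl)methanol
Conditions: i-Bu2AlH (2.5 equiv), CH2Cl2, −78 to 0 °C; aq potassium sodium tartrate work-up
Reagents that add atoms: none
Why: Aluminium hydride reduction of the ester to the primary alcohol, which does not cleave aryl C–Br bonds, and the three bromines should keep the ring too electron-poor for ionization of the indol-3-ylmethanol.

Step 13
Reactants: 18 (2,5,6-tribromo-1-methylindol-3-yl)methanol
Product: 19 2,5,6-tribromo-1-methylindole-3-carbaldehyde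
Conditions: MnO2, CH2Cl2, rt
Reagents that add atoms: none
Why: MnO2 oxidation of a benzylic-type heteroarylmethanol to the aldehyde, which cannot over-oxidize and leaves the C–Br bonds intact.

Compound list
1 | p-toluenesulfonylmethyl isocyanide (TosMIC) | [C-]#[N+]CS(=O)(=O)c1ccc(C)cc1 | starting material
2 | methyl (E)-4,4-dimethoxybut-2-enoate | COC(OC)/C=C/C(=O)OC | starting material
3 | methyl 4-(dimethoxymethyl)-1H-pyrrole-3-carboxylate | COC(=O)c1c[nH]cc1C(OC)OC | intermediate
4 | methyl 4-(dimethoxymethyl)-1-methylpyrrole-3-carboxylate | COC(=O)c1cn(C)cc1C(OC)OC | intermediate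
5 | methyl 4-formyl-1-methylpyrrole-3-carboxylate | COC(=O)c1cn(C)cc1C=O | intermediate
6 | methyl 2-[bis(2,2,2-trifluoroethoxy)phosphoryl]acetate | COC(=O)CP(=O)(OCC(F)(F)F)OCC(F)(F)F | starting material
7 | methyl 2,2-dibromo-2-[bis(2,2,2-trifluoroethoxy)phosphoryl]acetate | COC(=O)C(Br)(Br)P(=O)(OCC(F)(F)F)OCC(F)(F)F | intermediate
8 | methyl 2-bromo-2-[bis(2,2,2-trifluoroethoxy)phosphoryl]acetate (racemic) | COC(=O)C(Br)P(=O)(OCC(F)(F)F)OCC(F)(F)F | intermediate
9 | methyl 4-[(E)-2-bromo-3-methoxy-3-oxoprop-1-en-1-yl]-1-methylpyrrole-3-carboxylate | COC(=O)c1cn(C)cc1/C=C(Br)\C(=O)OC | intermediate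
10 | methyl 4-[(E)-2-bromo-3-hydroxyprop-1-en-1-yl]-1-methylpyrrole-3-carboxylate | COC(=O)c1cn(C)cc1/C=C(Br)\CO | intermediate
11 | methyl 4-[(E)-2-bromo-3-oxoprop-1-en-1-yl]-1-methylpyrrole-3-carboxylate | COC(=O)c1cn(C)cc1/C=C(Br)\C=O | intermediate
12 | carbon tetrabromide | BrC(Br)(Br)Br | starting material
13 | methyl 1-methyl-4-[(1E)-2,4,4-tribromobuta-1,3-dien-1-yl]pyrrole-3-carboxylate | COC(=O)c1cn(C)cc1/C=C(Br)\C=C(Br)Br | intermediate
14 | methyl 4-[(E)-2,4-dibromobut-1-en-3-yn-1-yl]-1-methylpyrrole-3-carboxylate | COC(=O)c1cn(C)cc1/C=C(Br)\C#CBr | intermediate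
15 | methyl 5,6-dibromo-1-methylindole-3-carboxylate | COC(=O)c1cn(C)c2cc(Br)c(Br)cc12 | intermediate
16 | methyl 5,6-dibromo-2-lithio-1-methylindole-3-carboxylate | COC(=O)c1c([Li])n(C)c2cc(Br)c(Br)cc12 | intermediate
17 | methyl 2,5,6-tribromo-1-methylindole-3-carboxylate | COC(=O)c1c(Br)n(C)c2cc(Br)c(Br)cc12 | intermediate
18 | (2,5,6-tribromo-1-methylindol-3-yl)methanol | OCc1c(Br)n(C)c2cc(Br)c(Br)cc12 | intermediate
19 | 2,5,6-tribromo-1-methylindole-3-carbaldehyde | Cn1c(Br)c(C=O)c2cc(Br)c(Br)cc21 | target

Total step count: 13. Longest linear sequence: 11 steps (steps 1, 2 and 5 to 13); steps 3 and 4 form a two-step side branch that joins at step 5.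

Steps most likely to fail

1. Step 10 (key step). The pyrrole α-carbon may attack the gold-bound alkyne before the bromine has migrated, which would fix a bromine on C7 instead of C6, or the bromoalkyne may oligomerize and foul the catalyst. The fallback uses known chemistry and installs the C6 bromine after ring closure. It sets out from 11. Homologation with Me3SiC(Li)N2 (Colvin rearrangement, THF, −78 °C to rt) should give the terminal enyne methyl 4-[(E)-2-bromobut-1-en-3-yn-1-yl]-1-methylpyrrole-3-carboxylate F1. PtCl2-catalysed cycloisomerization in toluene at 80 °C, for which the direct 6-endo and the vinylidene pathways converge on one product because the alkyne is terminal, should give methyl 5-bromo-1-methylindole-3-carboxylate F2. Br2 in acetic acid should then brominate C6, the position known to react in indole-3-carboxylates once C5 is occupied, and the route is rejoined at 15.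

2. Step 6. Hydride may also be delivered to the ring ester, or the cis-disposed alkoxide may lactonize onto it. The fallback differentiates the two esters by hydrolysis instead of by hydride and sets out from 9. LiOH (1 equiv) in THF–H2O at 0 °C should cleave only the activated acrylate ester to (E)-2-bromo-3-[4-(methoxycarbonyl)-1-methylpyrrol-3-yl]prop-2-enoic acid F3. Isobutyl chloroformate and N-methylmorpholine convert it into the mixed isobutyl carbonic anhydride F4, and NaBH4 in THF–H2O at 0 °C reduces this to the alcohol without touching a methyl ester. The route is rejoined at 10.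

3. Step 11. The amide base may deprotonate next to a ring bromine, leading to loss of LiBr (aryne formation) or bromine migration, or C2 metalation may be incomplete. The fallback brings in the C2 bromine and the formyl group together by Vilsmeier-type bromoformylation of an oxindole and sets out from 15. Saponification (KOH, aq EtOH, reflux) gives 5,6-dibromo-1-methylindole-3-carboxylic acid F5, which should lose CO2 on heating in acid to give 5,6-dibromo-1-methylindole F6. Pyridinium tribromide in aqueous tert-butanol oxidizes this to 3,3,5,6-tetrabromo-1-methylindolin-2-one F7, and Zn in AcOH removes the two C3 bromines to give 5,6-dibromo-1-methylindolin-2-one F8. POBr3 and DMF in CHCl3 at reflux should then deliver the 2-bromo-3-formylindole directly, rejoining the route at 19.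

Further compounds
F1 | step 10 | methyl 4-[(E)-2-bromobut-1-en-3-yn-1-yl]-1-methylpyrrole-3-carboxylate | COC(=O)c1cn(C)cc1/C=C(Br)\C#C
F2 | step 10 | methyl 5-bromo-1-methylindole-3-carboxylate | COC(=O)c1cn(C)c2ccc(Br)cc12
F3 | step 6 | (E)-2-bromo-3-[4-(methoxycarbonyl)-1-methylpyrrol-3-yl]prop-2-enoic acid | COC(=O)c1cn(C)cc1/C=C(Br)\C(=O)O
F4 | step 6 | mixed isobutyl carbonic anhydride of acid F3 | COC(=O)c1cn(C)cc1/C=C(Br)\C(=O)OC(=O)OCC(C)C
F5 | step 11 | 5,6-dibromo-1-methylindole-3-carboxylic acid | OC(=O)c1cn(C)c2cc(Br)c(Br)cc12
F6 | step 11 | 5,6-dibromo-1-methylindole | Cn1ccc2cc(Br)c(Br)cc21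
F7 | step 11 | 3,3,5,6-tetrabromo-1-methylindolin-2-one | CN1C(=O)C(Br)(Br)c2cc(Br)c(Br)cc21
F8 | step 11 | 5,6-dibromo-1-methylindolin-2-one | CN1C(=O)Cc2cc(Br)c(Br)cc21
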